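Remark on the chemistry: atom labels follow the chromene (O1, C2, C3, C4, C4a, C5 to C8, C8a; benzene ring = ring A, pyran ring = ring B) and the side chain (C1' ketone, C2' methylene, C3' carbinol). The descriptor at C3' of the target is read from the SMILES as S.

## Analysis of the target

Target 14 is a 2,2-dimethyl-2H-chromene whose ring A carries a hydroxyl at C5, a 3-hydroxy-3-phenylpropanoyl chain at C6 and a methoxy group at C7, that is, a β-hydroxydihydrochalcone. Ring A is pentasubstituted, only C8 bears hydrogen, and its three oxygens are all different (free phenol, methyl ether, ring ether O1). The single stereocentre is the benzylic carbinol C3' (S); nothing else in the molecule can relay its configuration, so it must come from a catalyst, a reagent or a bought building block. The sensitive parts are the aldol unit C1' to C3' (loss of water to the enone, retro-aldol cleavage in base, ring closure of the free C5 phenol onto the enone) and the styrene-type C3=C4 bond of ring B (acid, electrophilic halogen, hydrogenation). The hard bond is C6–C1': C6 lies between two oxygen-bearing carbons, so the ketone is di-ortho-substituted and twisted, and an electrophilic acylation would have to choose between the electronically similar C6 and C8. The plan rests on C1' being a lone carbonyl carbon between C6 and the C2' methylene, so that it can be supplied as carbon monoxide 11 while C2', C3' and the phenyl ring come from acetophenone 10. The resulting 1,3-diketone 12 has one carbonyl buried between the C5 and C7 oxygens and one ordinary benzoyl carbonyl, and this difference allows the stereocentre to be set afterwards by a selective reduction.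

## Retrosynthetic reasoning

**14 to 13.** The last bond cut is the O–CH2 bond of a methoxymethyl acetal on the C5 oxygen. The phenol stays masked to the end because a free hydroxyl beside C6 would intercept the acylpalladium intermediate of the key step and would let an ortho-hydroxy diketone close to a cyclic hemiketal. The forward step has to free the phenol without dehydrating or ionising the aldol unit.

**13 to 12.** The C3'–H bond is cut, which takes the carbinol back to the C3' carbonyl of diketone 12. The cut is made here because the two carbonyls of 12 differ so strongly in access that a catalyst can pick one. It also lets the chain be assembled at the diketone level, where it is enolised, cannot eliminate and carries no stereocentre. The forward reaction has to deliver hydride to C3' only, and to one face.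

**12 to 9, 10 and 11.** Both bonds at C1' are cut, C6–C1' and C1'–C2'. Cutting only C1'–C2' or C2'–C3' would leave a carbon substituent still to be forced onto the hindered C6. Cutting both bonds turns the crowded carbonyl into carbon monoxide 11, and the insertion of 11 moves the metal away from the two ortho oxygens. The partners are then aryl iodide 9 and the commodity ketone 10. The forward step must form the aroylpalladium species faster than any direct aryl–enolate coupling and stop after one acylation.

**9 to 7 through 8.** The C6–I bond is cut to the aryllithium 8, which comes from 7 by deprotonation. C6–H is the only hydrogen flanked by the acetal oxygen and the methoxy oxygen, so the acetal that protects the phenol also places the metal. An electrophilic iodination would not discriminate C6 from C8 and would endanger C3=C4.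

**7 to 6.** The acetal O–C bond is cut to phenol 6. This is a simple protection that also installs the directing group.

**6 to 2 and 3 through 5 and 4.** Ring B is opened at O1–C2, the retron of an oxa-6π electrocyclisation of ortho-quinone methide 5. The chain is then cut at C3–C4, the addition of alkenyl nucleophile 3 to the formyl carbon of 2, via triol 4. Routing the four-carbon unit through the aldehyde carbon fixes C4a between two equivalent oxygens, so closure onto either gives the same chromene. A direct annulation of an unsymmetrical phenol would give two regioisomers.

**2 to 1.** The O–CH3 bond at the oxygen para to the formyl group is cut, which leads to the commercial trihydroxy aldehyde 1. The forward step must methylate only that oxygen.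

## Alternatives that were turned down

**Alternative 1:** Ring A is taken apart at C5–C4a, C8–C8a and C5–C6 into 3-methoxycyclobut-2-en-1-one A1 and the prenyl-bearing siloxyalkyne A2.
- Forward key step: heating opens A1 to a vinylketene, which adds to A2 in a [2+2] sense; a second four-electron opening, a six-electron closure and tautomerisation give phenol A3.
- For it: ring A arrives regiodefined, and the two oxygens flanking C4a are already distinguished (free hydroxyl at C5, silyl ether at the future O1). On this point it is stronger than the chosen route, which needs a selective methylation and relies on symmetry.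
- Against it: the oxygenation pattern of ring A can be bought. A1 and A2 are sensitive reagents that each need their own synthesis. A3 still lacks ring B (protection, desilylation and an oxidative closure that also introduces C3=C4), the whole C6 chain and the stereocentre.
- Comparison: the C6 versus C8 question returns unchanged when the chain is attached, and the step count to the stage of 7 is roughly doubled. The chosen route buys ring A and spends its key step on the bonds around C1'.

**Alternative 2:** Ring B is disconnected at C3–C4 and O1–C2 into aldehyde 2, 2-methylprop-1-enylboronic acid A4 and a secondary amine.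
- Forward key step: the iminium ion of 2 accepts the alkenyl group from a phenol-bound boronate, the amine is expelled, and the quinone methide closes to chromenol A5, which is identical with 6.
- For it: it needs no excess organometallic, tolerates both free phenols and can run with catalytic amine. For making ring B it is as good as or better than the Grignard addition of step 2, and it is therefore kept as the reserve for that step.
- Against it: as a strategy it solves the easy part. Its product is 6, so the C6 functionalisation, the acyl chain and the stereocentre are all still unplanned, and no step is saved.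
- Comparison: the chosen strategy contains an equivalent ring B construction and also defines how the hindered ketone and C3' are made.

**Alternative 3:** C6–C1' and C5–O are cut together, giving a C5–C6 aryne from silyl triflate A6 and the enantiopure silyloxy acid A7.
- Forward key step: a fluoride source unveils the aryne. The carboxylate oxygen of A7 adds at C5, distal to the C7 methoxy group, and the aryl anion at C6 attacks the ester carbonyl, a formal insertion into the acyl–oxygen bond. The product is the ortho-hydroxyaryl ketone A8, the C3' silyl ether of the target.
- For it: it is the most convergent plan. The stereocentre arrives ready-made, and the phenol appears unprotected, so the endgame is one mild desilylation and not acid on an aldol. On convergency and on the mildness of the last step it is stronger than the chosen route.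
- Against it: A6 needs silylation at C6 and triflation at C5, which is the same C6 problem as for 9 with more steps and a more delicate product. A7 needs a separate enantioselective preparation. The aryne is generated beside C3=C4 and can be lost to ene or cycloaddition pathways. The insertion can stop at the aryl ester. Basic fluoride can eliminate the β-silyloxy group of A7.
- Comparison: the chosen route uses a stable, isolable aryl iodide, commodity partners 10 and 11, and a catalytic cycle whose steps are each understood for hindered aryl iodides. It pays for this with one catalytic asymmetric step and an acidic deprotection.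

Key step: step 5

## Route

Step 1
Reactants: 1 2,4,6-trihydroxybenzaldehyde
Product: 2 2,6-dihydroxy-4-methoxybenzaldehyde
Conditions: MeI (1.0 equiv), K2CO3 (1.0 equiv), DMF, 0 °C to rt
Reagents that add atoms: iodomethane, CI
Why: Williamson O-methylation; with one equivalent of weak base the 4-hydroxyl (para to the formyl group, not tied up in a hydrogen bond to the carbonyl) is ionised and alkylated first, so the symmetric mono-ether should predominate. Over-methylated material and unreacted 1 differ enough in polarity to be removed.

Step 2
Reactants: 2 2,6-dihydroxy-4-methoxybenzaldehyde; 3 2-methylprop-1-enylmagnesium bromide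
Product: 6 7-methoxy-2,2-dimethyl-2H-chromen-5-ol, via benzylic triol 4 (not isolated), via ortho-quinone methide 5 (not isolated)
Conditions: 3 (3.5 equiv, THF solution), THF, 0 °C to rt; aq NH4Cl; then toluene, PPTS (cat.), 80 °C
Reagents that add atoms: none
Why: Two equivalents of the Grignard reagent make the magnesium phenoxides and a third adds 1,2 to the chelated aldehyde to give 4. The electron-rich ortho-hydroxybenzylic allylic alcohol then loses water to 5, which closes by oxa-6π electrocyclisation. Because the former aldehyde carbon sits between two equivalent oxygens, either closure gives the same chromene.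

Step 3
Reactants: 6 7-methoxy-2,2-dimethyl-2H-chromen-5-ol
Product: 7 7-methoxy-5-(methoxymethoxy)-2,2-dimethyl-2H-chromene
Conditions: MOMCl (1.3 equiv), i-Pr2NEt (2 equiv), CH2Cl2, 0 °C to rt
Reagents that add atoms: chloromethyl methyl ether, COCCl
Why: O-alkylation of the phenol with an α-chloro ether under amine base. The acetal protects the phenol from the acylpalladium chemistry of step 5 and serves as the ortho director for step 4.

Step 4
Reactants: 7 7-methoxy-5-(methoxymethoxy)-2,2-dimethyl-2H-chromene
Product: 9 6-iodo-7-methoxy-5-(methoxymethoxy)-2,2-dimethyl-2H-chromene, via 6-lithio chromene 8 (not isolated)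
Conditions: n-BuLi (1.2 equiv), Et2O, 0 °C; then I2 (1.3 equiv), THF, −78 °C to rt; aq Na2S2O3
Reagents that add atoms: iodine, II
Why: Directed ortho-metalation; C6–H lies between the acetal and the methoxy group, and the acetal binds lithium through both of its oxygens, so C6 should be deprotonated in preference to C8, which has only two simple ether neighbours. Aryllithium 8 takes up iodine at low temperature much faster than iodine can add to C3=C4.

Step 5
Reactants: 9 6-iodo-7-methoxy-5-(methoxymethoxy)-2,2-dimethyl-2H-chromene; 10 acetophenone; 11 carbon monoxide
Product: 12 1-[7-methoxy-5-(methoxymethoxy)-2,2-dimethyl-2H-chromen-6-yl]-3-phenylpropane-1,3-dione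
Conditions: 10 (2 equiv), CO (2 bar), Pd(OAc)2 (5 mol %), Xantphos [4,5-bis(diphenylphosphino)-9,9-dimethylxanthene] (6 mol %), MgCl2 (2 equiv), Et3N (4 equiv), 1,4-dioxane, 80 °C; aq citric acid work-up
Reagents that add atoms: none
Why: This is a palladium-catalysed carbonylative α-arylation of a ketone with an aryl iodide, a known three-component route to 1,3-diketones. Pd(OAc)2 is reduced in the flask to a zerovalent palladium–Xantphos complex, which inserts into the C6–I bond of 9; CO then binds and migratory insertion gives a divalent aroylpalladium iodide. MgCl2 and Et3N enolise 10 softly to a magnesium enolate, whose carbon attacks the aroylpalladium unit (through a palladium-bound enolate and reductive elimination), forming C1'–C2' after C6–C1' and returning zerovalent palladium. No ring is closed and no stereocentre is formed. The step needs carbonylative coupling to beat direct arylation: the arylpalladium is flanked by the C5 and C7 oxygens, so moving the metal one carbon outward by CO insertion relieves strain, and the CO atmosphere keeps the acyl form populated. It needs C- rather than O-acylation, which the chelating magnesium enolate and the wide bite angle of the ligand (fast reductive elimination at carbon) favour. It needs a single acylation: 12 is far more acidic than 10 and is held as its magnesium diketonate, which is hindered and weakly nucleophilic. The cis-disubstituted C3=C4 bond is a poor Heck acceptor and the acetal should survive the weakly basic medium.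

Step 6
Reactants: 12 1-[7-methoxy-5-(methoxymethoxy)-2,2-dimethyl-2H-chromen-6-yl]-3-phenylpropane-1,3-dione
Product: 13 (3S)-3-hydroxy-1-[7-methoxy-5-(methoxymethoxy)-2,2-dimethyl-2H-chromen-6-yl]-3-phenylpropan-1-one
Conditions: RuCl(p-cymene)[(S,S)-TsDPEN] (2 mol %), HCO2H/Et3N (5:2), CH2Cl2, 25 °C
Reagents that add atoms: none
Why: Noyori–Ikariya asymmetric transfer hydrogenation; the ruthenium hydride and the ligand N–H deliver hydride and proton to the benzoyl carbonyl only, because the C1' carbonyl is di-ortho-substituted, twisted and shielded. The (S,S)-ligand seats the phenyl group of the substrate against the η6-arene (CH/π contact), which, as for simple aryl alkyl ketones, should give the (S)-carbinol. Formic acid makes the reduction irreversible and the weakly acidic medium avoids retro-aldol cleavage.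

Step 7
Reactants: 13 (3S)-3-hydroxy-1-[7-methoxy-5-(methoxymethoxy)-2,2-dimethyl-2H-chromen-6-yl]-3-phenylpropan-1-one
Product: 14 (3S)-3-hydroxy-1-(5-hydroxy-7-methoxy-2,2-dimethyl-2H-chromen-6-yl)-3-phenylpropan-1-one
Conditions: HCl (0.5 M) in MeOH/THF, 0 °C to rt; aq NaHCO3
Reagents that add atoms: none
Why: Acid-catalysed acetal exchange with methanol; an aryl methoxymethyl ether ortho to a carbonyl is among the most labile of its kind, because the departing phenol is a good leaving group and ends hydrogen-bonded to the C1' carbonyl. At or below room temperature the aldol unit should neither lose water nor ionise at C3', so the configuration set in step 6 is kept.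

## Compound list

1 | 2,4,6-trihydroxybenzaldehyde | O=Cc1c(O)cc(O)cc1O | starting material
2 | 2,6-dihydroxy-4-methoxybenzaldehyde | COc1cc(O)c(C=O)c(O)c1 | intermediate
3 | 2-methylprop-1-enylmagnesium bromide | CC(C)=C[Mg]Br | starting material
4 | 2-(1-hydroxy-3-methylbut-2-en-1-yl)-5-methoxybenzene-1,3-diol (racemic, not isolated) | COc1cc(O)c(C(O)C=C(C)C)c(O)c1 | intermediate
5 | 5-hydroxy-3-methoxy-6-(3-methylbut-2-en-1-ylidene)cyclohexa-2,4-dien-1-one (not isolated) | O=C1C=C(OC)C=C(O)C1=CC=C(C)C | intermediate
6 | 7-methoxy-2,2-dimethyl-2H-chromen-5-ol | COc1cc(O)c2C=CC(C)(C)Oc2c1 | intermediate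
7 | 7-methoxy-5-(methoxymethoxy)-2,2-dimethyl-2H-chromene | COCOc1cc(OC)cc2OC(C)(C)C=Cc12 | intermediate
8 | [7-methoxy-5-(methoxymethoxy)-2,2-dimethyl-2H-chromen-6-yl]lithium (not isolated) | COCOc1c([Li])c(OC)cc2OC(C)(C)C=Cc12 | intermediate
9 | 6-iodo-7-methoxy-5-(methoxymethoxy)-2,2-dimethyl-2H-chromene | COc1cc2c(c(OCOC)c1I)C=CC(C)(C)O2 | intermediate
10 | acetophenone | CC(=O)c1ccccc1 | starting material
11 | carbon monoxide | [C-]#[O+] | starting material
12 | 1-[7-methoxy-5-(methoxymethoxy)-2,2-dimethyl-2H-chromen-6-yl]-3-phenylpropane-1,3-dione | COc1cc2c(c(OCOC)c1C(=O)CC(=O)c1ccccc1)C=CC(C)(C)O2 | intermediate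
13 | (3S)-3-hydroxy-1-[7-methoxy-5-(methoxymethoxy)-2,2-dimethyl-2H-chromen-6-yl]-3-phenylpropan-1-one | COc1cc2c(c(OCOC)c1C(=O)C[C@H](O)c1ccccc1)C=CC(C)(C)O2 | intermediate
14 | (3S)-3-hydroxy-1-(5-hydroxy-7-methoxy-2,2-dimethyl-2H-chromen-6-yl)-3-phenylpropan-1-one | COc1cc2c(c(O)c1C(=O)C[C@H](O)c1ccccc1)C=CC(C)(C)O2 | target

## Step count and risks

Total step count: 7. Longest linear sequence: 7 steps (1 to 14); compounds 3, 10 and 11 are bought.

**Step 5 (key step).** The most likely failure is slow capture of the congested aroylpalladium intermediate by the enolate. Loss of CO with direct arylation, reduction of the C–I bond, or acylation of the enolate at oxygen could then take over, because the electrophilic carbon is shielded by two ortho oxygens.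
Fallback: it sets out from 9 and returns at 12. Iodine–lithium exchange on 9 (n-BuLi, THF, −78 °C) regenerates 8, which is acylated with N-methoxy-N-methylacetamide to give the methyl ketone 1-[7-methoxy-5-(methoxymethoxy)-2,2-dimethyl-2H-chromen-6-yl]ethan-1-one F1. A crossed Claisen condensation of F1 with methyl benzoate (NaH, THF, reflux) then gives 12. The carbonyl carbon is here brought in by a hard organolithium and not by a metal acyl.

**Step 4.** Deprotonation may compete at C8, where the in-plane lone pair of O1 and the methoxy group can also hold lithium, and the regioisomeric iodide would be hard to remove. Addition of n-BuLi across the styrene-type C3=C4 bond is a lesser risk.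
Fallback: it sets out from 6 and returns at 9. Phenol 6 is converted (NaH, Et2NC(O)Cl, THF) into 7-methoxy-2,2-dimethyl-2H-chromen-5-yl diethylcarbamate F2. The carbamate is a much stronger director, whose only free ortho position is C6, and it is lithiated at −78 °C (s-BuLi, TMEDA, THF), where ether-directed metalation at C8 is too slow. Iodine gives 6-iodo-7-methoxy-2,2-dimethyl-2H-chromen-5-yl diethylcarbamate F3. Hydrolysis (KOH, EtOH/H2O, reflux) gives 6-iodo-7-methoxy-2,2-dimethyl-2H-chromen-5-ol F4, and the conditions of step 3 convert F4 into 9.

**Step 6.** Diketone 12 is almost wholly enolised and can bind ruthenium as a diketonate, so turnover may stall. Alternatively the site or face selectivity may erode, because the "alkyl" side of this aryl ketone is a chelating β-keto unit and not a plain chain. If only the sense of induction is wrong, the (R,R)-complex is used.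
Fallback: the stereocentre is bought and not made; it sets out from 9 and returns at 13. Commercial ethyl (S)-3-hydroxy-3-phenylpropanoate is converted (MeNHOMe·HCl, i-PrMgCl, THF) into (3S)-3-hydroxy-N-methoxy-N-methyl-3-phenylpropanamide F5. Its hydroxyl is masked as the chloromagnesium alkoxide (i-PrMgCl, 1 equiv, −20 °C). Aryllithium 8, regenerated from 9 by iodine–lithium exchange (n-BuLi, THF, −78 °C), is added to it, and aqueous work-up gives 13 directly.

**Step 7.** Acid may promote loss of water from the aldol unit to the enone, followed by closure of the freed C5 phenol onto it. Ionisation at C3' with racemisation, or acid-catalysed addition to C3=C4, are further possibilities.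
Fallback: the protecting group is changed before the chain is built, so that the last step is a fluoride desilylation; it sets out from 9 and returns at 14. Acidic methanolysis of 9 (HCl, MeOH, rt; nothing acid-labile is present yet) gives the iodophenol F4 already described under step 4. Silylation (TBSOTf, 2,6-lutidine, CH2Cl2) gives tert-butyl[(6-iodo-7-methoxy-2,2-dimethyl-2H-chromen-5-yl)oxy]dimethylsilane F6. The conditions of step 5 give 1-{5-[(tert-butyldimethylsilyl)oxy]-7-methoxy-2,2-dimethyl-2H-chromen-6-yl}-3-phenylpropane-1,3-dione F7. The conditions of step 6 give (3S)-1-{5-[(tert-butyldimethylsilyl)oxy]-7-methoxy-2,2-dimethyl-2H-chromen-6-yl}-3-hydroxy-3-phenylpropan-1-one F8. Bu4NF buffered with AcOH (THF, 0 °C) then gives 14.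

**Step 2.** The doubly deprotonated aldehyde is a poor, 2,6-disubstituted electrophile, so addition of the hindered alkenyl Grignard reagent may stall. The quinone methide may also oligomerise before it cyclises.
Fallback: it sets out from 2 and returns at 6. Aldehyde 2 is condensed with 2-methylprop-1-enylboronic acid (A4) and dibenzylamine in dioxane at 90 °C. Alkenyl transfer from the phenol-bound boronate to the iminium carbon gives 2-[1-(dibenzylamino)-3-methylbut-2-en-1-yl]-5-methoxybenzene-1,3-diol F9. On heating, F9 expels the amine to give the same quinone methide 5, which closes to 6; no organometallic base is involved.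

## Further compounds

F1 | step 5 | 1-[7-methoxy-5-(methoxymethoxy)-2,2-dimethyl-2H-chromen-6-yl]ethan-1-one | COc1cc2c(c(OCOC)c1C(C)=O)C=CC(C)(C)O2
F2 | step 4 | 7-methoxy-2,2-dimethyl-2H-chromen-5-yl diethylcarbamate | CCN(CC)C(=O)Oc1cc(OC)cc2OC(C)(C)C=Cc12
F3 | step 4 | 6-iodo-7-methoxy-2,2-dimethyl-2H-chromen-5-yl diethylcarbamate | CCN(CC)C(=O)Oc1c(I)c(OC)cc2OC(C)(C)C=Cc12
F4 | step 4 | 6-iodo-7-methoxy-2,2-dimethyl-2H-chromen-5-ol | COc1cc2OC(C)(C)C=Cc2c(O)c1I
F5 | step 6 | (3S)-3-hydroxy-N-methoxy-N-methyl-3-phenylpropanamide | CON(C)C(=O)C[C@H](O)c1ccccc1
F6 | step 7 | tert-butyl[(6-iodo-7-methoxy-2,2-dimethyl-2H-chromen-5-yl)oxy]dimethylsilane | COc1cc2OC(C)(C)C=Cc2c(O[Si](C)(C)C(C)(C)C)c1I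
F7 | step 7 | 1-{5-[(tert-butyldimethylsilyl)oxy]-7-methoxy-2,2-dimethyl-2H-chromen-6-yl}-3-phenylpropane-1,3-dione | COc1cc2OC(C)(C)C=Cc2c(O[Si](C)(C)C(C)(C)C)c1C(=O)CC(=O)c1ccccc1
F8 | step 7 | (3S)-1-{5-[(tert-butyldimethylsilyl)oxy]-7-methoxy-2,2-dimethyl-2H-chromen-6-yl}-3-hydroxy-3-phenylpropan-1-one | COc1cc2OC(C)(C)C=Cc2c(O[Si](C)(C)C(C)(C)C)c1C(=O)C[C@H](O)c1ccccc1
F9 | step 2 | 2-[1-(dibenzylamino)-3-methylbut-2-en-1-yl]-5-methoxybenzene-1,3-diol | COc1cc(O)c(C(C=C(C)C)N(Cc2ccccc2)Cc2ccccc2)c(O)c1
A1 | alternative 1 | 3-methoxycyclobut-2-en-1-one | O=C1C=C(OC)C1
A2 | alternative 1 | triisopropyl[(5-methylhex-4-en-1-yn-1-yl)oxy]silane | CC(C)=CCC#CO[Si](C(C)C)(C(C)C)C(C)C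
A3 | alternative 1 | 5-methoxy-2-(3-methylbut-2-enyl)-3-(triisopropylsilyloxy)phenol | COc1cc(O)c(CC=C(C)C)c(O[Si](C(C)C)(C(C)C)C(C)C)c1
A4 | alternative 2 | 2-methylprop-1-enylboronic acid | CC(C)=CB(O)O
A5 | alternative 2 | 5-hydroxy-7-methoxy-2,2-dimethyl-2H-chromene (identical with 6) | COc1cc(O)c2C=CC(C)(C)Oc2c1
A6 | alternative 3 | 7-methoxy-2,2-dimethyl-6-(trimethylsilyl)-2H-chromen-5-yl trifluoromethanesulfonate | COc1cc2OC(C)(C)C=Cc2c(OS(=O)(=O)C(F)(F)F)c1[Si](C)(C)C
A7 | alternative 3 | (3S)-3-[(tert-butyldimethylsilyl)oxy]-3-phenylpropanoic acid | OC(=O)C[C@H](O[Si](C)(C)C(C)(C)C)c1ccccc1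
A8 | alternative 3 | (3S)-3-[(tert-butyldimethylsilyl)oxy]-1-(5-hydroxy-7-methoxy-2,2-dimethyl-2H-chromen-6-yl)-3-phenylpropan-1-one | COc1cc2c(c(O)c1C(=O)C[C@H](O[Si](C)(C)C(C)(C)C)c1ccccc1)C=CC(C)(C)O2
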